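**Retrosynthetic overview**
- Feature: in the nine-membered lactone (ring O, C1–C8), the carbonyl C1 and the carbinol C5 are both oxygenated. C2–C4 bridge them on one side and C6–C8–O on the other. They are therefore read as the two carbons of a tetrasubstituted enol ether C1=C5 shared by a cyclopentene (C1–C5) and a dihydropyran (O, C1, C5–C8).
- Endgame: the target comes from Z-selective semihydrogenation of the desilylated C7 alkynoate. This comes from acylation of C7-OH with (R)-4-silyloxyoct-2-ynoic acid, and that alcohol from chelate-controlled reduction of the C5 ketone of the 5-oxo lactone.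
- Key disconnection: the 5-oxo lactone comes from ozonolysis of the C1=C5 bond of the hexahydrocyclopenta[b]pyran, which merges the five- and six-membered rings into the nine-membered ring.
- The enol ether comes from its conjugated isomer, a bicyclic vinylogous ester (C1=C2–C3=O). On this template C4 is set by methylation and enolate hydroxylation, C3 by hydride, and C2 by diimide after the alkene has been moved by bromination and dehydrobromination. All of this is done without acid, because the tertiary allylic C4–O bond next to the C1=C5 enol ether would ionise.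
- Ring order: the six-membered ring comes first, as a δ-lactone from L-rhamnal diacetate (C7 and C8 from the chiral pool, C6 by cuprate addition). The five-membered ring follows by intramolecular Claisen condensation, with the pyran re-closed as an enol ether. The nine-membered ring comes last.

Key step: step 14

Remark: the labels C1–C8 are those of the target lactone (C1 carbonyl, C8 methyl carbinol on the ring oxygen) in every intermediate, and C4' is the side-chain carbinol.

Step 1
Reactants: 1 3,4-di-O-acetyl-L-rhamnal (3,4-di-O-acetyl-6-deoxy-L-glucal)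
Product: 2 (5R,6S)-5-acetoxy-6-methyl-5,6-dihydro-2H-pyran-2-one
Conditions: mCPBA, BF3·OEt2 (cat.), CH2Cl2, −20 °C
Reagents that add atoms: 3-chloroperoxybenzoic acid (mCPBA) O=C(OO)c1cccc(Cl)c1
Why: Ferrier-type ionisation of the allylic acetate, capture of the allyl oxocarbenium ion at C1 by the peracid and fragmentation of the anomeric perester is the known one-pot oxidation of glycal esters to 2-enono-1,5-lactones, and it leaves the chiral-pool centres C7 and C8 untouched.

Step 2
Reactants: 2 (5R,6S)-5-acetoxy-6-methyl-5,6-dihydro-2H-pyran-2-one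
Product: 3 (5R,6S)-5-hydroxy-6-methyl-5,6-dihydro-2H-pyran-2-one
Conditions: Novozym 435 (immobilised Candida antarctica lipase B), n-BuOH, MTBE, 35 °C
Reagents that add atoms: none
Why: Lipase-catalysed transesterification removes the acetate under neutral conditions and so avoids the elimination to a 2-pyranone that an alkoxide base would cause.

Step 3
Reactants: 3 (5R,6S)-5-hydroxy-6-methyl-5,6-dihydro-2H-pyran-2-one
Product: 4 (5R,6S)-5-(benzyloxy)-6-methyl-5,6-dihydro-2H-pyran-2-one
Conditions: BnOC(=NH)CCl3, TfOH (cat.), CH2Cl2–cyclohexane, 0 °C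
Reagents that add atoms: benzyl 2,2,2-trichloroacetimidate N=C(OCc1ccccc1)C(Cl)(Cl)Cl
Why: Acid-catalysed trichloroacetimidate benzylation needs no base and puts on O7 a group that is a poor leaving group toward cuprates, survives the enolate chemistry, can chelate zinc in step 15 and is removed orthogonally to silyl ethers.

Step 4
Reactants: 4 (5R,6S)-5-(benzyloxy)-6-methyl-5,6-dihydro-2H-pyran-2-one; 5 methyllithium
Product: 6 (4S,5R,6S)-5-(benzyloxy)-4,6-dimethyloxan-2-one (C1 and C5–C8 of the target, with C6-Me, C7-OBn and C8-Me all trans)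
Conditions: MeLi (2 equiv per Cu), CuI, Et2O, 0 °C; then 4, −78 °C; aq NH4Cl
Reagents that add atoms: methyllithium [Li]C (used as Me2CuLi, [Li+].C[Cu-]C)
Why: Conjugate addition of the Gilman cuprate to the half-chair enoate occurs anti to the neighbouring C7 benzyloxy group, so the C6 methyl ends trans to O7 and the all-equatorial C6/C7/C8 triad results.

Step 5
Reactants: 6 (4S,5R,6S)-5-(benzyloxy)-4,6-dimethyloxan-2-one; 7 1-bromobut-2-yne
Product: 8 (3S,4S,5R,6S)-5-(benzyloxy)-3-(but-2-yn-1-yl)-4,6-dimethyloxan-2-one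
Conditions: LiN(iPr)2, THF, −78 °C; 7, DMPU, −78 to −40 °C
Reagents that add atoms: 1-bromobut-2-yne CC#CCBr
Why: SN2 alkylation of the lactone enolate with the reactive propargylic bromide takes place trans to the C6 methyl, and the configuration at C5 has no lasting consequence because C5 becomes sp2 in step 12.

Step 6
Reactants: 8 (3S,4S,5R,6S)-5-(benzyloxy)-3-(but-2-yn-1-yl)-4,6-dimethyloxan-2-one
Product: 9 (3S,4S,5R,6S)-5-(benzyloxy)-4,6-dimethyl-3-(2-oxobutyl)oxan-2-one
Conditions: NaAuCl4·2H2O (cat.), THF–H2O, rt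
Reagents that add atoms: water O
Why: Gold-catalysed alkyne hydration is steered by 5-exo-dig participation of the lactone carbonyl oxygen at the proximal alkyne carbon, so the ketone appears at C3 and the 1,4-dicarbonyl array C1/C3 results.

Step 7
Reactants: 9 (3S,4S,5R,6S)-5-(benzyloxy)-4,6-dimethyl-3-(2-oxobutyl)oxan-2-one
Product: 11 (2S,3R,4S,4aS)-3-(benzyloxy)-2,4,7-trimethyl-3,4,4a,5-tetrahydrocyclopenta[b]pyran-6(2H)-one (vinylogous ester O–C1=C2(Me)–C3=O), via hydroxy dione 10 (not isolated)
Conditions: KOtBu, THF–tBuOH, reflux; aq HCl to pH 3; then p-TsOH (cat.), toluene, Dean–Stark, reflux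
Reagents that add atoms: none
Why: Intramolecular Claisen (Dieckmann-type) condensation of the ethyl ketone enolate (C2) onto the lactone carbonyl (C1) is the standard closure of 2-methylcyclopentane-1,3-diones from 4-oxohexanoates, after which acid-catalysed enol etherification by the freed C8 hydroxyl can reach only C1 (six-membered ring) and equilibrates C5 so that all four pyran substituents are equatorial.

Step 8
Reactants: 11 bicyclic vinylogous ester; 12 iodomethane
Product: 13 (2S,3R,4S,4aR,5R)-3-(benzyloxy)-2,4,5,7-tetramethyl-3,4,4a,5-tetrahydrocyclopenta[b]pyran-6(2H)-one (major C4 epimer drawn)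
Conditions: LiN(iPr)2, THF, −78 °C; MeI
Reagents that add atoms: iodomethane CI
Why: Kinetic alpha-prime deprotonation of the vinylogous ester (Stork–Danheiser-type enolate) and SN2 methylation place the methyl carbon on C4, mainly anti to C6, and this centre is planarised again in step 9.

Step 9
Reactants: 13 C4-methyl vinylogous ester
Product: 14 (2S,3R,4S,4aR,5R)-3-(benzyloxy)-5-hydroxy-2,4,5,7-tetramethyl-3,4,4a,5-tetrahydrocyclopenta[b]pyran-6(2H)-one
Conditions: KN(SiMe3)2, THF, −78 °C; 2-(phenylsulfonyl)-3-phenyloxaziridine; aq NH4Cl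
Reagents that add atoms: 2-(phenylsulfonyl)-3-phenyloxaziridine O=S(=O)(c1ccccc1)N1OC1c1ccccc1
Why: Enolate hydroxylation with the N-sulfonyloxaziridine (Davis oxidation) delivers oxygen to the tetrasubstituted C3–C4 enolate from the face opposite the C5–C6 bond, which relays the configuration of the pyran to the tertiary carbinol C4 in the required sense.

Step 10
Reactants: 14 tertiary alpha-hydroxy vinylogous ester
Product: 15 (2S,3R,4S,4aR,5R,6R)-3-(benzyloxy)-2,4,5,7-tetramethyl-2,3,4,4a,5,6-hexahydrocyclopenta[b]pyran-5,6-diol (C3-OH trans to C4-OH)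
Conditions: LiAlH4, Et2O, −20 to 0 °C; H2O, aq NaOH work-up
Reagents that add atoms: none
Why: 1,2-Reduction of the vinylogous ester carbonyl by LiAlH4 comes from the face that carries the C4 alkoxide (which can deliver hydride) and is free of the C4 methyl and of C6, giving the C3/C4 trans-diol, while the basic work-up keeps the glycal-like allylic alcohol from ionising.

Step 11
Reactants: 15 trans-diol
Product: 16 bis(triethylsilyl) ether of 15 (C3-OTES and C4-OTES, enol ether still C1=C2)
Conditions: Et3SiOTf, 2,6-lutidine, CH2Cl2, −78 to 0 °C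
Reagents that add atoms: triethylsilyl triflate CC[Si](CC)(CC)OS(=O)(=O)C(F)(F)F
Why: Silyl triflate silylation buffered with 2,6-lutidine caps the secondary and the hindered tertiary hydroxyl in one operation without free acid.

Step 12
Reactants: 16 bis(triethylsilyl) ether
Product: 18 3-(benzyloxy)-2,4,5-trimethyl-7-methylidene-5,6-bis(triethylsilyloxy)-2,3,4,5,6,7-hexahydrocyclopenta[b]pyran (2-alkoxy diene C5=C1–C2=CH2), via allylic bromide 17 (not isolated)
Conditions: NBS (1 equiv), NaHCO3, CH2Cl2, −78 to −20 °C; then DBU, −20 °C to rt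
Reagents that add atoms: none
Why: Electrophilic bromination of the enol ether at C2, from the face opposite the C3 silyloxy group, gives a bromo oxocarbenium ion that can lose a proton only from C5, which moves the enol ether into the ring-fusion position C1=C5, and E2 dehydrobromination of the tertiary allylic bromide, whose only anti-periplanar hydrogens are on the methyl group because H3 is syn to bromine, gives the alkoxy diene, both being known reactions of ketone enol ethers.

Step 13
Reactants: 18 alkoxy diene
Product: 19 3-(benzyloxy)-2,4,5,7-tetramethyl-5,6-bis(triethylsilyloxy)-2,3,4,5,6,7-hexahydrocyclopenta[b]pyran, C1=C5 enol ether, configuration 2S,3R,4R,6S,7R,8S in target numbering (C2-Me, C3-OTES and C4-Me on one face of the cyclopentene, C4-OTES on the other)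
Conditions: 2-nitrobenzenesulfonylhydrazide, Et3N, CH2Cl2, rt
Reagents that add atoms: none
Why: Diimide reduction adds two hydrogens suprafacially to the unhindered 1,1-disubstituted alkene only, the tetrasubstituted enol ether being inert, and from the face opposite the adjacent C3 silyloxy group, so the C2 methyl ends cis to O3.

Step 14
Reactants: 19 hexahydrocyclopenta[b]pyran enol ether
Product: 21 8-(benzyloxy)-3,5,7,9-tetramethyl-4,5-bis(triethylsilyloxy)oxonane-2,6-dione (nine-membered 5-oxo lactone, 2S,3R,4S,6R,7R,8S in target numbering, the descriptor changes at C4 and C6 being due to priorities only), via hydroperoxy ketal 20 (not isolated)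
Conditions: O3/O2, CH2Cl2–MeOH (4:1), NaHCO3, Sudan Red 7B, −78 °C; then Me2S, −78 °C to rt
Reagents that add atoms: ozone [O-][O+]=O
Why: Ozone adds as a 1,3-dipole to the only C=C of 19, the electron-rich tetrasubstituted C1=C5 enol ether, and the primary ozonide cycloreverts in the sense normal for enol ethers, to the C1 lactone carbonyl and a C5 carbonyl oxide that methanol traps as 20 and Me2S reduces to the ketone. The closest known reaction type is the oxidative cleavage of 2-oxabicyclo[4.3.0]non-1(6)-enes and their homologues with ozone, peracids or glycol-cleaving oxidants to nine- and ten-membered keto lactones. No ring is closed by bond formation: the ring O–C1–C2–C3–C4–C5–C6–C7–C8 is the periphery of the bicycle and is released when the shared C1–C5 bond is cut, so neither high dilution nor an activated seco acid is needed. No stereocentre is formed, and C2, C3, C4, C6, C7 and C8 are carried over unchanged from the five- and six-membered templates. The step needs chemoselectivity for the alkene over the benzyl and silyl ethers, which the large rate advantage of the enol ether, the low temperature and the indicator dye that marks the end point should secure. It also needs handling free of acid and base, secured by NaHCO3 and the neutral Me2S work-up, because the tertiary allylic C4 silyloxy group of 19 ionises with acid and C6 of 21 (alpha to the ketone, beta to OBn) would epimerise or eliminate with base.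

Step 15
Reactants: 21 5-oxo lactone
Product: 22 (5S)-alcohol, 8-(benzyloxy)-6-hydroxy-3,5,7,9-tetramethyl-4,5-bis(triethylsilyloxy)oxonan-2-one (2S,3R,4R,5S,6S,7R,8S in target numbering)
Conditions: Zn(BH4)2, Et2O–CH2Cl2, −30 to 0 °C; aq NH4Cl
Reagents that add atoms: none
Why: In this chelation-controlled reduction zinc bridges the C5 carbonyl and the C7 benzyloxy oxygen, the six-membered chelate holds the C6 methyl axial and hydride enters opposite to it, which gives the 5,7-syn and 5,6-syn alcohol, the same sense as the polar Felkin–Anh model predicts for the non-chelating C4 silyloxy group, while the weakly basic zinc alkoxide limits transannular acyl transfer.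

Step 16
Reactants: 22 C5 alcohol
Product: 23 C5 triethylsilyl ether of 22 (C3, C4 and C5 tris-OTES, C7-OBn)
Conditions: Et3SiOTf, 2,6-lutidine, CH2Cl2, −40 to 0 °C
Reagents that add atoms: triethylsilyl triflate CC[Si](CC)(CC)OS(=O)(=O)C(F)(F)F
Why: Silyl triflate silylation of the hindered C5 carbinol removes the one nucleophile that could attack the lactone carbonyl across the ring and leaves O7 as the only position still to be unmasked.

Step 17
Reactants: 23 tris(triethylsilyl) benzyl ether
Product: 24 C7 alcohol, 8-hydroxy-3,5,7,9-tetramethyl-4,5,6-tris(triethylsilyloxy)oxonan-2-one (stereocentres as in 23)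
Conditions: H2 (1 atm), Pd/C, EtOAc, rt
Reagents that add atoms: none
Why: Catalytic hydrogenolysis cleaves the benzyl ether under neutral conditions, is orthogonal to the three silyl ethers and meets no alkene at this stage.

Step 18
Reactants: 25 pentanoyl chloride; 26 bis(trimethylsilyl)acetylene
Product: 27 1-(trimethylsilyl)hept-1-yn-3-one
Conditions: AlCl3, CH2Cl2, 0 °C
Reagents that add atoms: bis(trimethylsilyl)acetylene C[Si](C)(C)C#C[Si](C)(C)C
Why: Friedel–Crafts-type acylation of the bis-silylated alkyne with ipso loss of one silyl group is the standard entry to silyl ynones.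

Step 19
Reactants: 27 1-(trimethylsilyl)hept-1-yn-3-one
Product: 28 (R)-1-(trimethylsilyl)hept-1-yn-3-ol
Conditions: Ru[(R,R)-TsDPEN](p-cymene) (cat.), iPrOH, rt
Reagents that add atoms: none
Why: Noyori-type asymmetric transfer hydrogenation of alkynyl ketones distinguishes the alkynyl from the alkyl flank, and the (R,R)-diamine complex should give the (R)-propargylic alcohol that becomes C4'.

Step 20
Reactants: 28 (R)-1-(trimethylsilyl)hept-1-yn-3-ol
Product: 29 (R)-hept-1-yn-3-ol
Conditions: K2CO3 (cat.), MeOH, 0 °C to rt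
Reagents that add atoms: none
Why: Base-catalysed methanolysis cleaves the alkynyl C–Si bond selectively and does not touch the carbinol centre.

Step 21
Reactants: 29 (R)-hept-1-yn-3-ol
Product: 30 (R)-triethyl(hept-1-yn-3-yloxy)silane
Conditions: Et3SiCl, imidazole, CH2Cl2, 0 °C
Reagents that add atoms: chlorotriethylsilane CC[Si](Cl)(CC)CC
Why: Imidazole-promoted silylation gives the side chain the same silyl group as the core, so that one mild fluoride step frees all hydroxyls later.

Step 22
Reactants: 30 (R)-triethyl(hept-1-yn-3-yloxy)silane; 31 carbon dioxide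
Product: 32 (R)-4-(triethylsilyloxy)oct-2-ynoic acid
Conditions: nBuLi, THF, −78 °C; CO2; cold dilute HCl to pH 4
Reagents that add atoms: carbon dioxide O=C=O
Why: Deprotonation of the terminal alkyne and carboxylation of the lithium acetylide is the direct route to 2-alkynoic acids and leaves C4' untouched.

Step 23
Reactants: 24 C7 alcohol; 32 (R)-4-(triethylsilyloxy)oct-2-ynoic acid
Product: 33 C7 (R)-4-(triethylsilyloxy)oct-2-ynoate of 24 (tetrakis-TES alkynoate)
Conditions: DCC, DMAP (cat.), CH2Cl2, −20 to 0 °C
Reagents that add atoms: (R)-4-(triethylsilyloxy)oct-2-ynoic acid CCCC[C@@H](O[Si](CC)(CC)CC)C#CC(=O)O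
Why: Steglich esterification at low temperature with only catalytic DMAP, as is usual for 2-alkynoic acids, acylates the single free hydroxyl at C7 and touches no stereocentre.

Step 24
Reactants: 33 tetrakis-TES alkynoate
Product: 34 C7 (R)-4-hydroxyoct-2-ynoate of the 3,4,5-trihydroxy lactone
Conditions: HF·pyridine, pyridine, THF, 0 °C to rt
Reagents that add atoms: none
Why: Buffered HF·pyridine desilylation removes all four triethylsilyl groups at the alkynoate stage, where the linear triple bond keeps the freed C4' hydroxyl away from the ester carbonyl so that butenolide formation cannot occur.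

Step 25
Reactants: 34 tetraol alkynoate
Product: 35 target, (2S,3R,4R,5S,6S,7R,8S)-3,4,5-trihydroxy-2,4,6,8-tetramethylnonan-8-olid-7-yl (2Z,4R)-4-hydroxyoct-2-enoate
Conditions: H2 (1 atm), Pd/CaCO3 poisoned with Pb(OAc)2 (Lindlar catalyst), quinoline, EtOAc, 0 °C
Reagents that add atoms: none
Why: Lindlar semihydrogenation adds hydrogen syn to the alkyne and should stop at the (Z)-enoate, and it is placed last so that the lactonisation-prone (Z)-4-hydroxy enoate and the translactonisation-prone triol lactone never meet acid, base or fluoride.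

**Compound list**
1 | 3,4-di-O-acetyl-L-rhamnal | C[C@@H]1OC=C[C@H](OC(C)=O)[C@H]1OC(C)=O | starting material
2 | (5R,6S)-5-acetoxy-6-methyl-5,6-dihydro-2H-pyran-2-one | C[C@@H]1OC(=O)C=C[C@H]1OC(C)=O | intermediate
3 | (5R,6S)-5-hydroxy-6-methyl-5,6-dihydro-2H-pyran-2-one | C[C@@H]1OC(=O)C=C[C@H]1O | intermediate
4 | (5R,6S)-5-(benzyloxy)-6-methyl-5,6-dihydro-2H-pyran-2-one | C[C@@H]1OC(=O)C=C[C@H]1OCc1ccccc1 | intermediate
5 | methyllithium | [Li]C | starting material
6 | (4S,5R,6S)-5-(benzyloxy)-4,6-dimethyloxan-2-one | C[C@@H]1OC(=O)C[C@H](C)[C@H]1OCc1ccccc1 | intermediate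
7 | 1-bromobut-2-yne | CC#CCBr | starting material
8 | (3S,4S,5R,6S)-5-(benzyloxy)-3-(but-2-yn-1-yl)-4,6-dimethyloxan-2-one | C[C@@H]1OC(=O)[C@@H](CC#CC)[C@H](C)[C@H]1OCc1ccccc1 | intermediate
9 | (3S,4S,5R,6S)-5-(benzyloxy)-4,6-dimethyl-3-(2-oxobutyl)oxan-2-one | C[C@@H]1OC(=O)[C@@H](CC(=O)CC)[C@H](C)[C@H]1OCc1ccccc1 | intermediate
10 | (4S)-4-[(2S,3R,4S)-3-(benzyloxy)-4-hydroxypentan-2-yl]-2-methylcyclopentane-1,3-dione (C2 enolisable) | C[C@H](O)[C@H](OCc1ccccc1)[C@@H](C)[C@@H]1CC(=O)C(C)C1=O | intermediate
11 | (2S,3R,4S,4aS)-3-(benzyloxy)-2,4,7-trimethyl-3,4,4a,5-tetrahydrocyclopenta[b]pyran-6(2H)-one | C[C@@H]1OC2=C(C)C(=O)C[C@H]2[C@H](C)[C@H]1OCc1ccccc1 | intermediate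
12 | iodomethane | CI | starting material
13 | (2S,3R,4S,4aR,5R)-3-(benzyloxy)-2,4,5,7-tetramethyl-3,4,4a,5-tetrahydrocyclopenta[b]pyran-6(2H)-one | C[C@@H]1OC2=C(C)C(=O)[C@H](C)[C@H]2[C@H](C)[C@H]1OCc1ccccc1 | intermediate
14 | (2S,3R,4S,4aR,5R)-3-(benzyloxy)-5-hydroxy-2,4,5,7-tetramethyl-3,4,4a,5-tetrahydrocyclopenta[b]pyran-6(2H)-one | C[C@@H]1OC2=C(C)C(=O)[C@](C)(O)[C@H]2[C@H](C)[C@H]1OCc1ccccc1 | intermediate
15 | (2S,3R,4S,4aR,5R,6R)-3-(benzyloxy)-2,4,5,7-tetramethyl-2,3,4,4a,5,6-hexahydrocyclopenta[b]pyran-5,6-diol | C[C@@H]1OC2=C(C)[C@@H](O)[C@](C)(O)[C@H]2[C@H](C)[C@H]1OCc1ccccc1 | intermediate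
16 | bis(triethylsilyl) ether of 15 | C[C@@H]1OC2=C(C)[C@@H](O[Si](CC)(CC)CC)[C@](C)(O[Si](CC)(CC)CC)[C@H]2[C@H](C)[C@H]1OCc1ccccc1 | intermediate
17 | tertiary allylic bromide, C2(Br)(Me), enol ether at C1=C5 | C[C@@H]1OC2=C([C@H](C)[C@H]1OCc1ccccc1)[C@@](C)(O[Si](CC)(CC)CC)[C@H](O[Si](CC)(CC)CC)[C@@]2(C)Br | intermediate
18 | 7-methylidene alkoxy diene | C[C@@H]1OC2=C([C@H](C)[C@H]1OCc1ccccc1)[C@@](C)(O[Si](CC)(CC)CC)[C@H](O[Si](CC)(CC)CC)C2=C | intermediate
19 | hexahydrocyclopenta[b]pyran enol ether (key-step precursor) | C[C@@H]1OC2=C([C@H](C)[C@H]1OCc1ccccc1)[C@@](C)(O[Si](CC)(CC)CC)[C@H](O[Si](CC)(CC)CC)[C@@H]2C | intermediate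
20 | C5 methoxy hydroperoxy ketal of the nine-membered lactone (C5 undefined) | c1ccccc1CO[C@@H]1[C@@H](C)C(OC)(OO)[C@@](C)(O[Si](CC)(CC)CC)[C@H](O[Si](CC)(CC)CC)[C@H](C)C(=O)O[C@H]1C | intermediate
21 | 8-(benzyloxy)-3,5,7,9-tetramethyl-4,5-bis(triethylsilyloxy)oxonane-2,6-dione (key-step product) | c1ccccc1CO[C@@H]1[C@@H](C)C(=O)[C@@](C)(O[Si](CC)(CC)CC)[C@H](O[Si](CC)(CC)CC)[C@H](C)C(=O)O[C@H]1C | intermediate
22 | (5S)-alcohol of 21 | c1ccccc1CO[C@@H]1[C@@H](C)[C@H](O)[C@@](C)(O[Si](CC)(CC)CC)[C@H](O[Si](CC)(CC)CC)[C@H](C)C(=O)O[C@H]1C | intermediate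
23 | C3, C4, C5 tris(triethylsilyl) ether, C7-OBn | c1ccccc1CO[C@@H]1[C@@H](C)[C@H](O[Si](CC)(CC)CC)[C@@](C)(O[Si](CC)(CC)CC)[C@H](O[Si](CC)(CC)CC)[C@H](C)C(=O)O[C@H]1C | intermediate
24 | C7 alcohol, tris(triethylsilyl) ether | O[C@@H]1[C@@H](C)[C@H](O[Si](CC)(CC)CC)[C@@](C)(O[Si](CC)(CC)CC)[C@H](O[Si](CC)(CC)CC)[C@H](C)C(=O)O[C@H]1C | intermediate
25 | pentanoyl chloride | CCCCC(=O)Cl | starting material
26 | bis(trimethylsilyl)acetylene | C[Si](C)(C)C#C[Si](C)(C)C | starting material
27 | 1-(trimethylsilyl)hept-1-yn-3-one | CCCCC(=O)C#C[Si](C)(C)C | intermediate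
28 | (R)-1-(trimethylsilyl)hept-1-yn-3-ol | CCCC[C@@H](O)C#C[Si](C)(C)C | intermediate
29 | (R)-hept-1-yn-3-ol | CCCC[C@@H](O)C#C | intermediate
30 | (R)-triethyl(hept-1-yn-3-yloxy)silane | CCCC[C@@H](O[Si](CC)(CC)CC)C#C | intermediate
31 | carbon dioxide | O=C=O | starting material
32 | (R)-4-(triethylsilyloxy)oct-2-ynoic acid | CCCC[C@@H](O[Si](CC)(CC)CC)C#CC(=O)O | intermediate
33 | tetrakis(triethylsilyl) C7 alkynoate | CCCC[C@@H](O[Si](CC)(CC)CC)C#CC(=O)O[C@@H]1[C@@H](C)[C@H](O[Si](CC)(CC)CC)[C@@](C)(O[Si](CC)(CC)CC)[C@H](O[Si](CC)(CC)CC)[C@H](C)C(=O)O[C@H]1C | intermediate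
34 | tetraol C7 alkynoate | CCCC[C@@H](O)C#CC(=O)O[C@@H]1[C@@H](C)[C@H](O)[C@@](C)(O)[C@H](O)[C@H](C)C(=O)O[C@H]1C | intermediate
35 | CNP0205075.3 | CCCC[C@@H](O)/C=C\C(=O)O[C@@H]1[C@@H](C)[C@H](O)[C@@](C)(O)[C@H](O)[C@H](C)C(=O)O[C@H]1C | target

Total step count: 25. Longest linear sequence: 20 steps (steps 1–17 and 23–25).

**Steps most likely to fail**

1. **Step 12.**
   - What may go wrong: a second bromination of the newly formed enol ether, capture of the oxocarbenium ion by succinimide, ionisation of the allylic silyloxy groups by traces of HBr, or elimination toward C3 with formation of a cyclopentadiene.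
   - Fallback: the alkene shift is moved to the ketone stage, setting out from 14.
     - Exhaustive silylation under soft-enolisation conditions (Me3SiOTf, Et3N, CH2Cl2, 0 °C; H5 is the only enolisable hydrogen) would give the bis(trimethylsilyl) dienol ether F1.
     - Saegusa–Ito dehydrosilylation with Pd(OAc)2 in MeCN would give the cross-conjugated alpha-methylene ketone F2. From the carbon-bound alpha-palladium enolate, a beta-hydrogen is available only on the C2 methyl.
     - Buffered HF·pyridine would give the free hydroxy enone F3.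
     - LiAlH4 in Et2O at −78 °C, with hydride delivered from the face of the C4 alkoxide, would give the dienyl trans-diol F4.
     - Bis-silylation of F4 with Et3SiOTf and 2,6-lutidine comes back to the route at 18.

2. **Step 14.**
   - What may go wrong: diversion of the carbonyl oxide into rearrangement or oligomeric peroxides, slow oxidation of the benzyl ether if the end point is missed, or loss of the tertiary allylic silyloxy group before the alkene is cut.
   - Fallback: the same C1–C5 bond is cut in two stages, setting out from 19.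
     - Epoxidation with dimethyldioxirane in acetone–CH2Cl2 at −78 to −40 °C would give the epoxy ether F5.
     - Buffered hydrolysis (THF–H2O, NaHCO3) would give the C1,C5-dihydroxy hemiketal F6.
     - Glycol fission of F6 with Pb(OAc)4 and K2CO3 in CH2Cl2 comes back to the route at 21.

3. **Step 15.**
   - What may go wrong: poor facial selectivity if the flexible nine-membered ring does not adopt the C5/O7 chelate, or transannular attack of the C5 alkoxide on C1 with ring contraction to a six-membered lactone.
   - Fallback: hydride is steered from the other side of the ketone by a covalent boron chelate, setting out from 21.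
     - Selective methanolysis of the secondary C3 silyl ether (PPTS, MeOH–CH2Cl2, −10 °C; the tertiary C4 ether reacts more slowly) would give the C3-hydroxy ketone F7.
     - Narasaka–Prasad reduction (Et2BOMe, NaBH4, THF–MeOH, −78 °C) would give the 3,5-syn diol F8, held as its boronate until work-up.
     - Bis-silylation of F8 with Et3SiOTf and 2,6-lutidine comes back to the route at 23.

**Further compounds**
F1 | step 12 | bis(trimethylsilyl) dienol ether (C4-OTMS; C3(OTMS)=C2, C1=C5) | C[C@@H]1OC2=C([C@H](C)[C@H]1OCc1ccccc1)[C@@](C)(O[Si](C)(C)C)C(O[Si](C)(C)C)=C2C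
F2 | step 12 | alpha-methylene ketone, C4-OTMS | C[C@@H]1OC2=C([C@H](C)[C@H]1OCc1ccccc1)[C@@](C)(O[Si](C)(C)C)C(=O)C2=C
F3 | step 12 | alpha-methylene ketone, free C4-OH | C[C@@H]1OC2=C([C@H](C)[C@H]1OCc1ccccc1)[C@@](C)(O)C(=O)C2=C
F4 | step 12 | dienyl C3/C4 trans-diol | C[C@@H]1OC2=C([C@H](C)[C@H]1OCc1ccccc1)[C@@](C)(O)[C@H](O)C2=C
F5 | step 14 | C1–C5 epoxy ether (C1 and C5 undefined) | C[C@@H]1OC23OC2([C@H](C)[C@H]1OCc1ccccc1)[C@@](C)(O[Si](CC)(CC)CC)[C@H](O[Si](CC)(CC)CC)[C@@H]3C
F6 | step 14 | C1,C5-dihydroxy hemiketal (C1 and C5 undefined) | C[C@@H]1OC2(O)C(O)([C@H](C)[C@H]1OCc1ccccc1)[C@@](C)(O[Si](CC)(CC)CC)[C@H](O[Si](CC)(CC)CC)[C@@H]2C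
F7 | step 15 | C3-hydroxy 5-oxo lactone, C4-OTES | c1ccccc1CO[C@@H]1[C@@H](C)C(=O)[C@@](C)(O[Si](CC)(CC)CC)[C@H](O)[C@H](C)C(=O)O[C@H]1C
F8 | step 15 | 3,5-syn diol, C4-OTES | c1ccccc1CO[C@@H]1[C@@H](C)[C@H](O)[C@@](C)(O[Si](CC)(CC)CC)[C@H](O)[C@H](C)C(=O)O[C@H]1C
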